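Assumption: the target has no stereocentre and no stereogenic double bond (each prenyl alkene ends in two identical methyl groups), so it is achiral and "the single enantiomer given" is simply the compound as drawn.

## Retrosynthetic overview

1. The target comes from its tetra-MOM ether by global MOM removal in the last step.
2. The pyranone ring C is made from a 2-hydroxydeoxybenzoin plus one carbon from tert-butyl isocyanide. The key bond is O1–C2 (C–O), formed by Cu-catalysed addition of the phenol O–H across the isocyanide, followed by ring closure with loss of t-BuNH2.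
3. The deoxybenzoin comes from an A-ring acetophenone and a B-ring aryl bromide by Pd-catalysed enolate α-arylation.
4. The A ring comes from phloroacetophenone (double C-prenylation, bis-MOM). The B ring comes from 4-bromoresorcinol (bis-MOM, lithiation between the two OMOM groups, prenylation).
5. Ring order: rings A and B are bought intact; ring C is the only ring formed, in the penultimate step.

## Route

Step 1
Reactants: 1 1-(2,4,6-trihydroxyphenyl)ethan-1-one (phloroacetophenone); 2 1-bromo-3-methylbut-2-ene (prenyl bromide)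
Product: 3 1-[2,4,6-trihydroxy-3,5-bis(3-methylbut-2-en-1-yl)phenyl]ethan-1-one
Conditions: 2 (2.2 equiv), 10% aq KOH, 0 °C to rt; then cold dilute HCl to pH 4
Reagents that add atoms: prenyl bromide, CC(C)=CCBr
Why: Aqueous C-alkylation of the acylphloroglucinol polyphenoxide (deoxyhumulone-type C-prenylation); C3 and C5 are the only free ring carbons, so the diprenylation is regiochemically unambiguous, the yield is moderate, and no stereocentre is formed.

Step 2
Reactants: 3 1-[2,4,6-trihydroxy-3,5-bis(3-methylbut-2-en-1-yl)phenyl]ethan-1-one; 4 chloromethyl methyl ether (MOMCl)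
Product: 5 1-[2-hydroxy-4,6-bis(methoxymethoxy)-3,5-bis(3-methylbut-2-en-1-yl)phenyl]ethan-1-one
Conditions: MOMCl (2.3 equiv), i-Pr2NEt (3 equiv), CH2Cl2, 0 °C to rt
Reagents that add atoms: chloromethyl methyl ether, COCCl
Why: Williamson-type MOM ether formation; the para OH and one of the two equivalent ortho OH groups react, while the remaining ortho OH is held in the hydrogen bond to the ketone and stays free.

Step 3
Reactants: 6 4-bromobenzene-1,3-diol (4-bromoresorcinol); 4 chloromethyl methyl ether (MOMCl)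
Product: 7 1-bromo-2,4-bis(methoxymethoxy)benzene
Conditions: MOMCl (2.5 equiv), i-Pr2NEt (3 equiv), CH2Cl2, 0 °C to rt
Reagents that add atoms: chloromethyl methyl ether, COCCl
Why: Standard MOM ether formation on two unhindered phenols; the aryl bromide is untouched.

Step 4
Reactants: 7 1-bromo-2,4-bis(methoxymethoxy)benzene; 2 1-bromo-3-methylbut-2-ene (prenyl bromide)
Product: 9 1-bromo-2,4-bis(methoxymethoxy)-3-(3-methylbut-2-en-1-yl)benzene, via aryllithium 8 (not isolated)
Conditions: LDA (1.15 equiv), THF, −78 °C, 1 h; CuI (10 mol%), prenyl bromide (1.3 equiv), −78 °C to rt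
Reagents that add atoms: prenyl bromide, CC(C)=CCBr
Why: Directed ortho-metalation: the amide base removes the most acidic ring H, flanked by two OMOM groups, without bromine–lithium exchange, and Cu-catalysed SN2 allylation of the aryllithium gives the linear prenyl group.

Step 5
Reactants: 5 1-[2-hydroxy-4,6-bis(methoxymethoxy)-3,5-bis(3-methylbut-2-en-1-yl)phenyl]ethan-1-one; 9 1-bromo-2,4-bis(methoxymethoxy)-3-(3-methylbut-2-en-1-yl)benzene
Product: 10 1-[2-hydroxy-4,6-bis(methoxymethoxy)-3,5-bis(3-methylbut-2-en-1-yl)phenyl]-2-[2,4-bis(methoxymethoxy)-3-(3-methylbut-2-en-1-yl)phenyl]ethan-1-one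
Conditions: Pd2(dba)3 (2.5 mol%), XPhos (6 mol%), NaOt-Bu (3.2 equiv), THF, 65 °C
Reagents that add atoms: none
Why: Pd-catalysed ketone enolate α-arylation (Buchwald–Hartwig type) through the phenoxide/enolate dianion of the o-hydroxyacetophenone, which reacts at carbon; the methyl group is the only enolisable site, the ortho-substituted aryl group suppresses diarylation, and the trisubstituted prenyl alkenes and MOM ethers are inert.

Step 6
Reactants: 10 1-[2-hydroxy-4,6-bis(methoxymethoxy)-3,5-bis(3-methylbut-2-en-1-yl)phenyl]-2-[2,4-bis(methoxymethoxy)-3-(3-methylbut-2-en-1-yl)phenyl]ethan-1-one; 11 tert-butyl isocyanide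
Product: 13 3-[2,4-bis(methoxymethoxy)-3-(3-methylbut-2-en-1-yl)phenyl]-5,7-bis(methoxymethoxy)-6,8-bis(3-methylbut-2-en-1-yl)-4H-chromen-4-one, via aryl formimidate 12 (not isolated)
Conditions: t-BuNC (2.5 equiv), Cu2O (5 mol%), 1,10-phenanthroline (10 mol%), toluene, 90 °C, N2
Reagents that add atoms: tert-butyl isocyanide, CC(C)(C)[N+]#[C-]
Why: Proposed new method: Cu(I)-catalysed use of an isocyanide as a neutral methine donor for chromone annulation; the copper phenoxide of the single free, ketone-chelated OH undergoes 1,1-insertion of t-BuNC and protonolysis to give aryl formimidate 12 (the new O1–C2 bond), whose electrophilic C=N sits six atoms from the doubly activated benzylic α-carbon, so 6-exo enol addition and E1cB loss of volatile t-BuNH2 give the conjugated pyranone irreversibly (the alternative order, Cu-mediated α-C–H addition to the isocyanide followed by 6-endo O-attack, converges on the same product); the closest known reaction types are the Saegusa–Ito Cu-catalysed α-addition of O–H and acidic C–H bonds to isocyanides and the classical orthoformate or DMF-DMA one-carbon annulation of 2-hydroxydeoxybenzoins; MOM ethers and prenyl alkenes are inert to Cu(I)/isocyanide and no stereocentre is formed.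

Step 7
Reactants: 13 3-[2,4-bis(methoxymethoxy)-3-(3-methylbut-2-en-1-yl)phenyl]-5,7-bis(methoxymethoxy)-6,8-bis(3-methylbut-2-en-1-yl)-4H-chromen-4-one
Product: 14 Euchrenone b2, 3-[2,4-dihydroxy-3-(3-methylbut-2-en-1-yl)phenyl]-5,7-dihydroxy-6,8-bis(3-methylbut-2-en-1-yl)-4H-chromen-4-one
Conditions: 3 M HCl in MeOH–THF (1:1), 40–45 °C, monitored and stopped at full conversion
Reagents that add atoms: none
Why: Acid-catalysed acetal exchange of the four aryl MOM ethers with methanol (transacetalisation to dimethoxymethane); kept mild and short so the ortho-prenylphenols do not cyclise to chromans.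

## Compound list

1 | 1-(2,4,6-trihydroxyphenyl)ethan-1-one (phloroacetophenone) | CC(=O)c1c(O)cc(O)cc1O | starting material
2 | 1-bromo-3-methylbut-2-ene (prenyl bromide) | CC(C)=CCBr | starting material
3 | 1-[2,4,6-trihydroxy-3,5-bis(3-methylbut-2-en-1-yl)phenyl]ethan-1-one | CC(=O)c1c(O)c(CC=C(C)C)c(O)c(CC=C(C)C)c1O | intermediate
4 | chloromethyl methyl ether (MOMCl) | COCCl | starting material
5 | 1-[2-hydroxy-4,6-bis(methoxymethoxy)-3,5-bis(3-methylbut-2-en-1-yl)phenyl]ethan-1-one | CC(=O)c1c(O)c(CC=C(C)C)c(OCOC)c(CC=C(C)C)c1OCOC | intermediate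
6 | 4-bromobenzene-1,3-diol (4-bromoresorcinol) | Oc1ccc(Br)c(O)c1 | starting material
7 | 1-bromo-2,4-bis(methoxymethoxy)benzene | COCOc1ccc(Br)c(OCOC)c1 | intermediate
8 | [3-bromo-2,6-bis(methoxymethoxy)phenyl]lithium (not isolated) | [Li]c1c(OCOC)ccc(Br)c1OCOC | intermediate
9 | 1-bromo-2,4-bis(methoxymethoxy)-3-(3-methylbut-2-en-1-yl)benzene | COCOc1ccc(Br)c(OCOC)c1CC=C(C)C | intermediate
10 | 1-[2-hydroxy-4,6-bis(methoxymethoxy)-3,5-bis(3-methylbut-2-en-1-yl)phenyl]-2-[2,4-bis(methoxymethoxy)-3-(3-methylbut-2-en-1-yl)phenyl]ethan-1-one | O=C(Cc1ccc(OCOC)c(CC=C(C)C)c1OCOC)c1c(O)c(CC=C(C)C)c(OCOC)c(CC=C(C)C)c1OCOC | intermediate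
11 | tert-butyl isocyanide (2-isocyano-2-methylpropane) | CC(C)(C)[N+]#[C-] | starting material
12 | O-aryl N-tert-butylformimidate of 10, (E) at C=N, the phenol oxygen of 10 carrying CH=N-t-Bu (not isolated) | CC(C)(C)/N=C/Oc1c(CC=C(C)C)c(OCOC)c(CC=C(C)C)c(OCOC)c1C(=O)Cc1ccc(OCOC)c(CC=C(C)C)c1OCOC | intermediate
13 | 3-[2,4-bis(methoxymethoxy)-3-(3-methylbut-2-en-1-yl)phenyl]-5,7-bis(methoxymethoxy)-6,8-bis(3-methylbut-2-en-1-yl)-4H-chromen-4-one | COCOc1ccc(-c2coc3c(CC=C(C)C)c(OCOC)c(CC=C(C)C)c(OCOC)c3c2=O)c(OCOC)c1CC=C(C)C | intermediate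
14 | Euchrenone b2, 3-[2,4-dihydroxy-3-(3-methylbut-2-en-1-yl)phenyl]-5,7-dihydroxy-6,8-bis(3-methylbut-2-en-1-yl)-4H-chromen-4-one (achiral) | CC(C)=CCc1c(O)ccc(-c2coc3c(CC=C(C)C)c(O)c(CC=C(C)C)c(O)c3c2=O)c1O | target

## Step count and risks

Total steps: 7. Longest linear sequence: 5 (steps 1, 2, 5, 6, 7 from compound 1, or steps 3, 4, 5, 6, 7 from compound 6).

The three steps most likely to fail:

**Step 6 (the proposed new Cu/isocyanide annulation).** The hindered, chelated phenol may insert slowly, or the isocyanide may be consumed by the liberated amine. The fallback uses known chemistry and sets out from 10. Heating 10 with N,N-dimethylformamide dimethyl acetal in toluene at 85 °C gives the enaminone 3-(dimethylamino)-1-[2-hydroxy-4,6-bis(methoxymethoxy)-3,5-bis(3-methylbut-2-en-1-yl)phenyl]-2-[2,4-bis(methoxymethoxy)-3-(3-methylbut-2-en-1-yl)phenyl]prop-2-en-1-one F3. On brief warming in acetic acid or on silica gel this closes by addition–elimination of the phenol with loss of dimethylamine. This is the standard deoxybenzoin-to-isoflavone conversion, and it comes back to the route at 13.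

**Step 5 (α-arylation in the presence of the free chelated phenol).** The phenoxide may bind palladium or the dianion may form poorly. The fallback sets out from 5 and removes the free OH from the coupling. Capping the remaining phenol (NaH, MOMCl, DMF, 0 °C) gives the fully protected ketone 1-[2,4,6-tris(methoxymethoxy)-3,5-bis(3-methylbut-2-en-1-yl)phenyl]ethan-1-one F1. This is α-arylated with 9 under ordinary mono-enolate conditions (Pd2(dba)3, XPhos, NaOt-Bu 2.2 equiv, toluene, 80 °C) to the penta-MOM deoxybenzoin 1-[2,4,6-tris(methoxymethoxy)-3,5-bis(3-methylbut-2-en-1-yl)phenyl]-2-[2,4-bis(methoxymethoxy)-3-(3-methylbut-2-en-1-yl)phenyl]ethan-1-one F2. Chelation-accelerated solvolysis of one of the two equivalent carbonyl-flanking MOM groups (catalytic HCl, MeOH, 0 °C, stopped after mono-cleavage) then comes back to the route at 10.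

**Step 7 (global MOM removal beside three ortho-prenylphenols).** Protic acid may cyclise the prenyl groups onto the neighbouring phenols. The fallback sets out from 13 and avoids Brønsted acid altogether. Silyl-transfer dealkoxymethylation with TESOTf and 2,2'-bipyridyl (CH2Cl2, 0 °C to rt) converts the four aryl MOM ethers into the tetrakis(triethylsilyl) ether 3-[2,4-bis(triethylsilyloxy)-3-(3-methylbut-2-en-1-yl)phenyl]-5,7-bis(triethylsilyloxy)-6,8-bis(3-methylbut-2-en-1-yl)-4H-chromen-4-one F4. Desilylation with AcOH-buffered TBAF in THF at 0 °C then comes back to the route at 14.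

## Further compounds

F1 | step 5 | 1-[2,4,6-tris(methoxymethoxy)-3,5-bis(3-methylbut-2-en-1-yl)phenyl]ethan-1-one | CC(=O)c1c(OCOC)c(CC=C(C)C)c(OCOC)c(CC=C(C)C)c1OCOC
F2 | step 5 | 1-[2,4,6-tris(methoxymethoxy)-3,5-bis(3-methylbut-2-en-1-yl)phenyl]-2-[2,4-bis(methoxymethoxy)-3-(3-methylbut-2-en-1-yl)phenyl]ethan-1-one | O=C(Cc1ccc(OCOC)c(CC=C(C)C)c1OCOC)c1c(OCOC)c(CC=C(C)C)c(OCOC)c(CC=C(C)C)c1OCOC
F3 | step 6 | 3-(dimethylamino)-1-[2-hydroxy-4,6-bis(methoxymethoxy)-3,5-bis(3-methylbut-2-en-1-yl)phenyl]-2-[2,4-bis(methoxymethoxy)-3-(3-methylbut-2-en-1-yl)phenyl]prop-2-en-1-one (mixture of C=C isomers) | CN(C)C=C(C(=O)c1c(O)c(CC=C(C)C)c(OCOC)c(CC=C(C)C)c1OCOC)c1ccc(OCOC)c(CC=C(C)C)c1OCOC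
F4 | step 7 | 3-[2,4-bis(triethylsilyloxy)-3-(3-methylbut-2-en-1-yl)phenyl]-5,7-bis(triethylsilyloxy)-6,8-bis(3-methylbut-2-en-1-yl)-4H-chromen-4-one | CC[Si](CC)(CC)Oc1ccc(-c2coc3c(CC=C(C)C)c(O[Si](CC)(CC)CC)c(CC=C(C)C)c(O[Si](CC)(CC)CC)c3c2=O)c(O[Si](CC)(CC)CC)c1CC=C(C)C
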